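The numbers of this flask were drawn at random within sensible limits.

How much target stands in this flask at the end of the run, and is it still rising?

    2 substrate → homo dimer (k1 = 0.0060 /M/s)
    precatalyst → free catalyst (k2 = 0.11 /s)
    substrate + free catalyst → catalyst intermediate A (k3 = 19000 /M/s)
    catalyst intermediate B → free catalyst + target (k4 = 22000 /s)
    substrate + catalyst intermediate B → spent catalyst (k5 = 0.10 /M/s)
    reagent + catalyst intermediate A → catalyst intermediate B (k6 = 190 /M/s)

substrate 1.5 M (fed, over 0.80 s); reagent 0.800 equiv; precatalyst 0.05 mol%; time 6.0 s; the fed solution adds 0.50 times the starting volume

1. the state of affairs at 6.0 s: stopped, and by what, or still going (the reagent has run out first / no working catalyst is left / it is still moving / all of the substrate has reacted)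
2. amount of target at 6.0 s, in percent of the substrate charged

- percentages count the substrate that a species holds: one homo dimer or spent catalyst counts as two
- two of one species on the left: rate k times its square, two consumed each time
- every charge counts on the volume at the start, and the solution that is fed holds the whole dose
- the reaction counts as stopped when no species that holds the substrate changes by six tenths of a point or more over the second half of the time
- run time (flask): 6.0 s

Take the feed as finished from the start, since its 0.80 s is shorter than the run, and spread every charge over the final volume, which puts the whole catalyst at 0.500 mM. Now compare the steps of the round: free catalyst meets substrate at 19000 /s and catalyst intermediate B falls apart at 22000 /s, but catalyst intermediate A meets reagent at 152 /s, slower than either. So the released catalyst sits as catalyst intermediate A, the resting state, and its step with reagent is the rate-limiting step of the round.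

Treat the reagent as pseudo-first-order, falling at 190 /M/s times [catalyst intermediate A] times [reagent]. But [catalyst intermediate A] climbs slowly, because the precatalyst has a half-life of 6.3 s, longer than the run. Integrate that rise, and the run counts as the whole catalyst working for 1.61 s. Call the reagent exposure the rate constant of the reagent step times the catalyst concentration released, integrated over time: 0.153.

For a first round, hold the reagent at its charge, which gives 12.2% target. Then put that answer back, since spent reagent slows the rate in proportion: going round to the end leaves the fraction exp(−exposure) of the reagent, and my reckoning gives 11.3% target. At 3.00 s the exposure is 0.0423, so target gains 8 percentage points after that, and I expect the flask to be still moving.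

The forecast says it is still moving, with 11.4%, and holds that “neither substrate, reagent nor catalyst runs out”.

The simulation gives 11.2% and it is still moving, with 51.7% of the catalyst still precatalyst at 6.00 s and 47.5% as catalyst intermediate A. With the exposure below one, the reagent reckons at 85.8% left, and the flask holds 86%.

Read the same flask at 25 s: the exposure becomes 1.57, the first round gives 125%, above the 80.0% the charges allow, and the second round gives 63.3% target with 20.8% of the reagent left. The simulation of that flask gives 62.9% target and 21% of the reagent.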